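**Assumption (remark on the chemistry):** the target has no stereocentre and no stereogenic double bond, so the SMILES is the full structure. Ring A of the target is numbered as a chroman (O1, C2, C3, C4, C4a, C5–C8, C8a); the pyranopyranones use the fused numbering O1, C2, C3, C4, C4a, C5(=O), O6, C7, C8, C8a.

## The problem

The target 16 (C25H30O5) is an achiral dihydrochalcone. Ring A is a phloroglucinol with free hydroxyls on C5 and C7, the acyl group on C6, and a 2,2-dimethyldihydropyran fused at C4a–C8a with O1 para to the acyl carbon. Ring B is a 4-hydroxy-3-prenylphenyl group joined through a saturated CH2–CH2–C(=O) bridge. With no stereocentre, the difficulty is regiochemical and chemoselective. In a preformed phloroglucinol the three oxygens and the two free ring carbons are nearly equivalent, so C-prenylation, the choice of the oxygen that closes the pyran, and acylation at C6 rather than C8 all tend to give isomer mixtures. The two C5 units must end differently: one cyclised and saturated on ring A, one an open trisubstituted olefin beside a free phenol on ring B. Acid closes such an ortho-prenylphenol to a chroman and hydrogen saturates it, so the usual chalcone route needs a conjugate reduction that spares the prenyl group, and a chalcone with free hydroxyls at both positions ortho to the ketone closes to a chromanone in base. The feature that makes the key step possible is that the six carbons of ring A (C5, C4a, C8a, C8, C7, C6), with oxygen on alternate carbons, are a folded triacetic acid unit. Cut at C5–C6 and rejoined from C5 to the C7 oxygen, they become the 2-pyranone ring of the 2H-pyrano[4,3-b]pyran-5-one 14, an isomer of 16 in which the pyran oxygen is already fixed on C8a and C6 is an exocyclic CH2 carrying the whole acyl chain.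

## Retrosynthesis

**16 to 14.** The C5–C6 bond of ring A is cut and C5 is rejoined to the C7 oxygen as a lactone, giving pyranone 14. The neighbouring cut at C6–C7 would lead to a pyrano[3,2-c]pyranone that cannot be reached from the nucleophilic C3 of a 4-hydroxypyranone. A cut at the aryl–acyl bond leads back to a Friedel–Crafts reaction on a phloroglucinol with two competing sites. Compound 14 contains no benzene ring A and no free ring A hydroxyl. The forward reaction asks methoxide to open the lactone to the keto ester 15, and the diketone carbon of 15 to close onto the ester by a Claisen condensation. No acid and no reducing agent are used, so the prenylphenol of ring B is untouched.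

**14 to 5 and 11.** The bond between the 7-CH2 group and the side-chain carbonyl is cut; this is the future aryl–acyl bond of 16, made before the aryl ring exists. The forward reaction is a Claisen acylation of the lithiated pyranone 12 (from 5) by the ester 11, carried as its phenolate 13. Pyranone 5 has a single acidic site, so the question of C6 against C8 does not arise. A cut at the CH2–CH2 bond of the bridge would need a ring B benzyl halide and a dianion alkylation and gains nothing.

**5 to 4, then to 1 and 2.** The O1–C2 and C4–C4a bonds are cut. Triacetic acid lactone 1 and 3-methylbut-2-enal 2 combine by Knoevenagel condensation to the oxatriene 3, which closes by oxa-6π electrocyclisation through the C4 oxygen to 4. This fixes which oxygen lies in the pyran ring, something an acid-catalysed addition of a prenyl cation to 1 would not do. The C3=C4 olefin of 4 is hydrogenated to 5 before any prenyl group is present in the synthesis.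

**11 to 9, 8, then 6 and 7.** The bond between ring B and its prenyl group is cut by an aromatic Claisen transform. Phenol 6 is O-alkylated with the propargylic chloride 7 to 8, semihydrogenated to the 1,1-dimethylallyl ether 9, and rearranged through dienone 10 to 11. The [3,3] shift delivers the prenyl group (not its branched isomer) to the ortho carbon; the para position is blocked and the two ortho positions are equivalent. Direct C-prenylation of 6 would give O- and C-alkylated and doubly alkylated mixtures.

## Roads not taken

**Alternative 1:** the most obvious cut is the Cα–Cβ bond of the bridge. Claisen–Schmidt condensation of 1-(5,7-dihydroxy-2,2-dimethylchroman-6-yl)ethanone A1 with 4-hydroxy-3-prenylbenzaldehyde A2 would give the chalcone A3, followed by 1,4-reduction.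
- A1 requires C-prenylation of a phloroglucinol ketone and an acid ring closure that can also give the 8-acetyl isomer A4.
- The hydroxyls at C5 and C7 of A3 add to the enone in base, so both need protection and later removal.
- The reduction must distinguish the enone from the prenyl olefin, which excludes plain hydrogenation.
- The chosen plan needs none of these operations and makes the bridge saturated from the start.

**Alternative 2:** cut the aryl–acyl bond. Friedel–Crafts or Houben–Hoesch acylation of 2,2-dimethylchroman-5,7-diol A5 with 3-(4-hydroxy-3-prenylphenyl)propanoic acid A6 or a derivative.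
- C6 and C8 of A5 are each activated by two oxygens, so the C8-acylated isomer A7 is expected beside the target.
- The Lewis or Brønsted acid needed would close the ortho-prenylphenol of A6 to a chroman.
- The chosen plan makes the same bond as an enolate acylation at the only acidic carbon of 5.

**Alternative 3:** cut the Cβ–aryl bond by strain release. The cyclopropanol A8 (from a ring A ester by Kulinkovich reaction) would be opened by palladium catalysis to a homoenolate and coupled with the aryl bromide A9.
- This gives the saturated bridge without a reduction, but leaves the whole regiochemical problem of ring A unsolved.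
- It places a tertiary cyclopropanol between two protected oxygens, where β-hydride elimination to the enone competes.
- It ends with acid removal of protecting groups next to a prenylphenol, and the run-up is longer than the whole chosen route.

Key step: step 7

## Route

Step 1
Reactants: 1 4-hydroxy-6-methyl-2H-pyran-2-one (triacetic acid lactone); 2 3-methylbut-2-enal
Product: 4 2,2,7-trimethyl-2H,5H-pyrano[4,3-b]pyran-5-one, via 6-methyl-3-(3-methylbut-2-en-1-ylidene)-2H-pyran-2,4(3H)-dione 3 (not isolated)
Conditions: ethylenediammonium diacetate (10 mol %), EtOAc, 70 °C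
Reagents that add atoms: none
Why: Knoevenagel condensation at the nucleophilic C3 of 1 followed by oxa-6π electrocyclisation of oxatriene 3 through the C4 oxygen (formal [3+3] annulation), a reaction well known for 4-hydroxy-2-pyranones and enals; it should give the 2-pyranone-fused 2H-pyran.

Step 2
Reactants: 4 2,2,7-trimethyl-2H,5H-pyrano[4,3-b]pyran-5-one
Product: 5 2,2,7-trimethyl-3,4-dihydro-2H,5H-pyrano[4,3-b]pyran-5-one
Conditions: H2 (1 atm), 5% Pd/C, EtOAc, rt, stopped after one equivalent of H2
Reagents that add atoms: none
Why: catalytic hydrogenation; the cis-disubstituted C3=C4 olefin should be reduced well before the more substituted double bonds of the 2-pyranone ring.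

Step 3
Reactants: 6 methyl 3-(4-hydroxyphenyl)propanoate; 7 3-chloro-3-methylbut-1-yne
Product: 8 methyl 3-[4-(2-methylbut-3-yn-2-yloxy)phenyl]propanoate
Conditions: DBU, CuCl2 (1 mol %), MeCN, 0 °C
Reagents that add atoms: none
Why: copper-catalysed O-alkylation of a phenol by a tertiary propargylic chloride, the standard entry to aryl 1,1-dimethylpropargyl ethers; the methyl ester tolerates DBU at 0 °C.

Step 4
Reactants: 8 methyl 3-[4-(2-methylbut-3-yn-2-yloxy)phenyl]propanoate
Product: 9 methyl 3-[4-(2-methylbut-3-en-2-yloxy)phenyl]propanoate
Conditions: H2 (1 atm), Pd/CaCO3 poisoned with Pb(OAc)2 (Lindlar catalyst), quinoline, EtOAc, rt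
Reagents that add atoms: none
Why: Lindlar semihydrogenation of a terminal alkyne stops at the alkene.

Step 5
Reactants: 9 methyl 3-[4-(2-methylbut-3-en-2-yloxy)phenyl]propanoate
Product: 11 methyl 3-[4-hydroxy-3-(3-methylbut-2-en-1-yl)phenyl]propanoate, via methyl 3-[3-(3-methylbut-2-en-1-yl)-4-oxocyclohexa-1,5-dien-1-yl]propanoate 10 (not isolated)
Conditions: PhNEt2, 130 °C, Ar
Reagents that add atoms: none
Why: aromatic Claisen rearrangement; the [3,3] shift turns the 1,1-dimethylallyl ether into the ortho prenyl group, the para position is blocked, both ortho positions are equivalent, and dienone 10 tautomerises to the phenol in the basic solvent.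

Step 6
Reactants: 5 2,2,7-trimethyl-3,4-dihydro-2H,5H-pyrano[4,3-b]pyran-5-one; 11 methyl 3-[4-hydroxy-3-(3-methylbut-2-en-1-yl)phenyl]propanoate
Product: 14 7-{4-[4-hydroxy-3-(3-methylbut-2-en-1-yl)phenyl]-2-oxobutyl}-2,2-dimethyl-3,4-dihydro-2H,5H-pyrano[4,3-b]pyran-5-one, via (2,2-dimethyl-5-oxo-3,4-dihydro-2H,5H-pyrano[4,3-b]pyran-7-yl)methyllithium 12 (not isolated), via lithium 4-(3-methoxy-3-oxopropyl)-2-(3-methylbut-2-en-1-yl)phenolate 13 (not isolated)
Conditions: 5 (2.2 equiv), LiN(iPr)2 (2.2 equiv), THF, −78 °C; 11 with LiN(SiMe3)2 (1.0 equiv), THF, −78 °C, added to 12; −78 to −20 °C; aq. NH4Cl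
Reagents that add atoms: none
Why: crossed Claisen acylation of the vinylogous enolate of a 6-methyl-2-pyranone by an ester; C4a is substituted so the 7-methyl group is the only acidic site, the second equivalent of 12 deprotonates the product and prevents double addition, and the phenol is carried as its lithium salt.

Step 7
Reactants: 14 7-{4-[4-hydroxy-3-(3-methylbut-2-en-1-yl)phenyl]-2-oxobutyl}-2,2-dimethyl-3,4-dihydro-2H,5H-pyrano[4,3-b]pyran-5-one
Product: 16 1-(5,7-dihydroxy-2,2-dimethyl-3,4-dihydro-2H-chromen-6-yl)-3-[4-hydroxy-3-(3-methylbut-2-en-1-yl)phenyl]propan-1-one (target), via methyl 6-{6-[4-hydroxy-3-(3-methylbut-2-en-1-yl)phenyl]-2,4-dioxohexyl}-2,2-dimethyl-3,4-dihydro-2H-pyran-5-carboxylate 15 (not isolated)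
Conditions: Mg(OMe)2 (6 equiv), MeOH, reflux, Ar; cold 0.5 M HCl
Reagents that add atoms: none
Why: Methoxide from Mg(OMe)2 adds to the lactone carbonyl C5 of 14 and the C5–O6 bond breaks, giving ester 15 with its 2,4-dioxohexyl chain held as a magnesium β-diketonate. The diketonate carbon (the former 7-CH2) then attacks the ester carbonyl in a Dieckmann-type Claisen condensation, methoxide leaves, and enolisation of the resulting 2-acylcyclohexane-1,3-dione gives aromatic ring A; the net change is an isomerisation in which ring atom O6 is exchanged for carbon. The closest known reaction type is the magnesium methoxide conversion of 6-(2-oxoalkyl)-2-pyranones into acylphloroglucinols. Ring A closes in the 6-exo-trig mode (6-(enolendo)-exo-trig), the two reacting carbons being held cis on the C4a=C8a double bond of the dihydropyran. No stereocentre is formed. The step needs C-acylation to win over aldol closure and over return to the pyranone: C4a, the only carbon that could act as aldol donor towards the side-chain ketone, bears no hydrogen, the CH2 next to the arylethyl group is far less acidic than the diketonate carbon, and only the Claisen product is trapped as an aromatic magnesium phenolate chelate. The pyran oxygen must end para to the acyl group because the O1–C8a bond of 14 is never broken. The β-alkoxyacrylate ester of 15 is neutral and therefore a better acceptor than the enolate-conjugated ester that closes in the 4-hydroxypyranone series.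

## Compound list

1 | 4-hydroxy-6-methyl-2H-pyran-2-one | CC1=CC(O)=CC(=O)O1 | starting material
2 | 3-methylbut-2-enal | CC(C)=CC=O | starting material
3 | 6-methyl-3-(3-methylbut-2-en-1-ylidene)-2H-pyran-2,4(3H)-dione (alkene geometry not defined) | CC(C)=CC=C1C(=O)C=C(C)OC1=O | intermediate
4 | 2,2,7-trimethyl-2H,5H-pyrano[4,3-b]pyran-5-one | CC1=CC2=C(C=CC(C)(C)O2)C(=O)O1 | intermediate
5 | 2,2,7-trimethyl-3,4-dihydro-2H,5H-pyrano[4,3-b]pyran-5-one | CC1=CC2=C(CCC(C)(C)O2)C(=O)O1 | intermediate
6 | methyl 3-(4-hydroxyphenyl)propanoate | COC(=O)CCc1ccc(O)cc1 | starting material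
7 | 3-chloro-3-methylbut-1-yne | CC(C)(Cl)C#C | starting material
8 | methyl 3-[4-(2-methylbut-3-yn-2-yloxy)phenyl]propanoate | COC(=O)CCc1ccc(OC(C)(C)C#C)cc1 | intermediate
9 | methyl 3-[4-(2-methylbut-3-en-2-yloxy)phenyl]propanoate | COC(=O)CCc1ccc(OC(C)(C)C=C)cc1 | intermediate
10 | methyl 3-[3-(3-methylbut-2-en-1-yl)-4-oxocyclohexa-1,5-dien-1-yl]propanoate | COC(=O)CCC1=CC(CC=C(C)C)C(=O)C=C1 | intermediate
11 | methyl 3-[4-hydroxy-3-(3-methylbut-2-en-1-yl)phenyl]propanoate | COC(=O)CCc1ccc(O)c(CC=C(C)C)c1 | intermediate
12 | (2,2-dimethyl-5-oxo-3,4-dihydro-2H,5H-pyrano[4,3-b]pyran-7-yl)methyllithium | [Li]CC1=CC2=C(CCC(C)(C)O2)C(=O)O1 | intermediate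
13 | lithium 4-(3-methoxy-3-oxopropyl)-2-(3-methylbut-2-en-1-yl)phenolate | [Li+].COC(=O)CCc1ccc([O-])c(CC=C(C)C)c1 | intermediate
14 | 7-{4-[4-hydroxy-3-(3-methylbut-2-en-1-yl)phenyl]-2-oxobutyl}-2,2-dimethyl-3,4-dihydro-2H,5H-pyrano[4,3-b]pyran-5-one | CC(C)=CCc1cc(CCC(=O)CC2=CC3=C(CCC(C)(C)O3)C(=O)O2)ccc1O | intermediate
15 | methyl 6-{6-[4-hydroxy-3-(3-methylbut-2-en-1-yl)phenyl]-2,4-dioxohexyl}-2,2-dimethyl-3,4-dihydro-2H-pyran-5-carboxylate | COC(=O)C1=C(CC(=O)CC(=O)CCc2ccc(O)c(CC=C(C)C)c2)OC(C)(C)CC1 | intermediate
16 | 1-(5,7-dihydroxy-2,2-dimethyl-3,4-dihydro-2H-chromen-6-yl)-3-[4-hydroxy-3-(3-methylbut-2-en-1-yl)phenyl]propan-1-one | CC(C)=CCc1cc(CCC(=O)c2c(O)cc3c(c2O)CCC(C)(C)O3)ccc1O | target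

## Step count and risks

Total steps: 7 (steps 1–2 make 5; steps 3–5 make 11; steps 6–7 join them). Longest linear sequence: 5 steps (3, 4, 5, 6, 7).

**Step 7 (key step).**
- What may go wrong: methoxide may add in a conjugate sense to C8a or C7 instead of the lactone carbonyl, opening one of the oxygen rings by trans-etherification. Once the acidic side chain is deprotonated the pyranone is an extended enolate and lactone opening may be slow. The electron-rich phenolate product may be oxidised in hot base if air is not excluded.
- Fallback: from 5, methanolysis of the neutral pyranone (NaOMe, MeOH, rt) should give methyl 2,2-dimethyl-6-(2-oxopropyl)-3,4-dihydro-2H-pyran-5-carboxylate F1. Its dianion (F1, 2 equiv, LiN(iPr)2, THF, −78 °C) would be acylated at the terminal methyl group by 11 (as 13), giving 15 as its enolate under aprotic conditions. Warming should then close ring A by the Dieckmann step and rejoin the route at 16. Here the lactone is opened before the acidic chain exists and no free methoxide is present during ring closure.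

**Step 6.**
- What may go wrong: proton transfer from the ester α-position of 13 to 12 in place of acylation, and aggregation of the lithium phenolate with low reactivity, leading to incomplete conversion.
- Fallback: from 11, Me(MeO)NH·HCl and iPrMgCl (THF, −20 °C) would give the Weinreb amide 3-[4-hydroxy-3-(3-methylbut-2-en-1-yl)phenyl]-N-methoxy-N-methylpropanamide F2. Its phenolate should take up one equivalent of 12 to a chelated tetrahedral adduct that neither enolises nor transfers a proton; aqueous work-up rejoins the route at 14.

**Step 2.**
- What may go wrong: over-reduction of the pyranone ring, or hydrogenolysis of the allylic C2–O1 bond.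
- Fallback: from 1, Tsuji–Trost C3-allylation (Pd(PPh3)4, 3-methylbut-2-en-1-yl acetate, DBU, THF) would give 4-hydroxy-6-methyl-3-(3-methylbut-2-en-1-yl)-2H-pyran-2-one F3. Acid-catalysed addition of the C4 hydroxyl to the olefin (TsOH, toluene, 60 °C) would close the dimethylpyran and rejoin the route at 5 without hydrogenation. The regiochemistry of this closure is less secure than in step 1, which is why it is only the fallback.

**Step 5.**
- What may go wrong: thermal fragmentation of the tertiary allyl ether with loss of isoprene, and closure of the product to a chroman if traces of acid are present.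
- Fallback: from 6, ortho-bromination (NBS, MeCN, 0 °C) would give methyl 3-(3-bromo-4-hydroxyphenyl)propanoate F4. Stille coupling with tributyl(3-methylbut-2-en-1-yl)stannane (Pd(PPh3)4, DMF, 90 °C) rejoins the route at 11.

## Further compounds

F1 | step 7 | methyl 2,2-dimethyl-6-(2-oxopropyl)-3,4-dihydro-2H-pyran-5-carboxylate | COC(=O)C1=C(CC(C)=O)OC(C)(C)CC1
F2 | step 6 | 3-[4-hydroxy-3-(3-methylbut-2-en-1-yl)phenyl]-N-methoxy-N-methylpropanamide | CON(C)C(=O)CCc1ccc(O)c(CC=C(C)C)c1
F3 | step 2 | 4-hydroxy-6-methyl-3-(3-methylbut-2-en-1-yl)-2H-pyran-2-one | CC(C)=CCC1=C(O)C=C(C)OC1=O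
F4 | step 5 | methyl 3-(3-bromo-4-hydroxyphenyl)propanoate | COC(=O)CCc1ccc(O)c(Br)c1
A1 | alternative 1 | 1-(5,7-dihydroxy-2,2-dimethyl-3,4-dihydro-2H-chromen-6-yl)ethan-1-one | CC(=O)c1c(O)cc2OC(C)(C)CCc2c1O
A2 | alternative 1 | 4-hydroxy-3-(3-methylbut-2-en-1-yl)benzaldehyde | CC(C)=CCc1cc(C=O)ccc1O
A3 | alternative 1 | (E)-1-(5,7-dihydroxy-2,2-dimethyl-3,4-dihydro-2H-chromen-6-yl)-3-[4-hydroxy-3-(3-methylbut-2-en-1-yl)phenyl]prop-2-en-1-one | CC(C)=CCc1cc(/C=C/C(=O)c2c(O)cc3OC(C)(C)CCc3c2O)ccc1O
A4 | alternative 1 | 1-(5,7-dihydroxy-2,2-dimethyl-3,4-dihydro-2H-chromen-8-yl)ethan-1-one | CC(=O)c1c(O)cc(O)c2CCC(C)(C)Oc12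
A5 | alternative 2 | 2,2-dimethyl-3,4-dihydro-2H-chromene-5,7-diol | CC1(C)CCc2c(O)cc(O)cc2O1
A6 | alternative 2 | 3-[4-hydroxy-3-(3-methylbut-2-en-1-yl)phenyl]propanoic acid | CC(C)=CCc1cc(CCC(=O)O)ccc1O
A7 | alternative 2 | 1-(5,7-dihydroxy-2,2-dimethyl-3,4-dihydro-2H-chromen-8-yl)-3-[4-hydroxy-3-(3-methylbut-2-en-1-yl)phenyl]propan-1-one | CC(C)=CCc1cc(CCC(=O)c2c(O)cc(O)c3CCC(C)(C)Oc23)ccc1O
A8 | alternative 3 | 1-[5,7-bis(methoxymethoxy)-2,2-dimethyl-3,4-dihydro-2H-chromen-6-yl]cyclopropan-1-ol | COCOc1cc2OC(C)(C)CCc2c(OCOC)c1C1(O)CC1
A9 | alternative 3 | 4-bromo-1-(methoxymethoxy)-2-(3-methylbut-2-en-1-yl)benzene | COCOc1ccc(Br)cc1CC=C(C)C
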